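**Retrosynthetic overview**

1. Phylloquinone is reached by oxidative demethylation of its hydroquinone dimethyl ether. No ring is formed in the route: both rings of the naphthalene are bought with menadione, and only the quinonoid ring changes oxidation level (quinone, dimethyl ether, quinone).
2. The key disconnection is C7'–C8' of the side chain (C1' is the ring-bound CH2, C16' the chain end). A C22 secondary (R)-tosylate (naphthalene plus C1'–C7') and a C11 Grignard reagent (C8'–C16') are joined by a copper-catalysed SN2 alkyl–alkyl coupling with inversion. Two electrophile-derived sp3 carbons are united after polarity reversal at C8'; the step completes the carbon skeleton and sets 7'R.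
3. Enabling feature: C7' is a CH(CH3) methine whose chain neighbours C6' and C8' are unbranched CH2 groups. It lies four bonds from the C2'=C3' alkene and seven from the quinonoid ring, so it behaves as an isolated methylcarbinyl centre: it maps onto the carbinol carbon of (R)-propylene oxide, is open to backside attack, and has no allylic or benzylic ionisation. C8' is primary, with its nearest branch (C11') three atoms away.
4. Left fragment: (R)-propylene oxide is opened by a silylbutynyl Grignard reagent to give (R)-hept-6-yn-2-ol. Zirconium-catalysed methylalumination and palladium-catalysed coupling with chloromethylated menadiol dimethyl ether fix the E C2'=C3' alkene; tosylation follows.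
5. Right fragment: (R)-citronellyl bromide supplies C11' and is extended by one carbon (formaldehyde), hydrogenated and brominated.

Key step: step 10

Remark: the SMILES is read as natural (2'E,7'R,11'R)-phylloquinone; (R)-citronellyl bromide, (R)-propylene oxide and (4-bromobut-1-yn-1-yl)trimethylsilane are taken as commercial.

**Route**

Step 1
Reactants: 1 menadione (2-methylnaphthalene-1,4-dione)
Product: 3 1,4-dimethoxy-2-methylnaphthalene, via menadiol 2 (not isolated)
Conditions: Na2S2O4, Bu4NBr (cat.), THF/H2O, rt, N2; then KOH, Me2SO4, 0 °C to rt
Reagents that add atoms: dimethyl sulfate, COS(=O)(=O)OC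
Why: Dithionite reduces the quinone to hydroquinone 2, whose two phenoxide oxygens are methylated in the same flask (reductive methylation, Williamson ether synthesis), so the air-sensitive hydroquinone is never handled.

Step 2
Reactants: 3 1,4-dimethoxy-2-methylnaphthalene
Product: 4 2-(chloromethyl)-1,4-dimethoxy-3-methylnaphthalene
Conditions: (CH2O)n, conc. aq. HCl, AcOH, 60 °C
Reagents that add atoms: formaldehyde (from paraformaldehyde), C=O; hydrogen chloride, Cl
Why: Blanc chloromethylation: protonated formaldehyde attacks C3, the only unsubstituted position of the electron-rich dimethoxy ring, and HCl converts the benzylic alcohol into the chloride.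

Step 3
Reactants: 5 (4-bromobut-1-yn-1-yl)trimethylsilane; 6 (R)-propylene oxide
Product: 8 (R)-7-(trimethylsilyl)hept-6-yn-2-ol, via silylbutynylmagnesium bromide 7 (not isolated)
Conditions: Mg, THF, rt; then CuI (10 mol %), 6, THF, −30 to 0 °C; H2O work-up
Reagents that add atoms: none
Why: Copper-catalysed SN2 opening of the terminal epoxide by the primary Grignard reagent occurs at the unsubstituted CH2, so the stereocentre of 6 is not touched and becomes the (R)-carbinol of 8.

Step 4
Reactants: 8 (R)-7-(trimethylsilyl)hept-6-yn-2-ol
Product: 9 (R)-hept-6-yn-2-ol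
Conditions: K2CO3 (0.2 equiv), MeOH, rt
Reagents that add atoms: none
Why: Methoxide-mediated protodesilylation of the alkynylsilane frees the terminal alkyne without affecting the carbinol centre.

Step 5
Reactants: 9 (R)-hept-6-yn-2-ol; 4 2-(chloromethyl)-1,4-dimethoxy-3-methylnaphthalene
Product: 11 (2R,6E)-8-(1,4-dimethoxy-3-methylnaphthalen-2-yl)-6-methyloct-6-en-2-ol, via alkenylalane 10 (not isolated)
Conditions: AlMe3 (3 equiv), Cp2ZrCl2 (0.25 equiv), CH2Cl2, 0 °C to rt; evaporate; then 4, Pd(PPh3)4 (5 mol %), THF, rt; dilute aq. HCl work-up
Reagents that add atoms: trimethylaluminium, C[Al](C)C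
Why: Negishi carboalumination (zirconium-catalysed syn-methylalumination, the hydroxyl being masked in the flask as its dimethylaluminium alkoxide) places CH3 on the internal and aluminium on the terminal alkyne carbon to give the (E)-alkenylalane 10, and zerovalent palladium-catalysed Negishi-type coupling with the benzylic chloride 4 proceeds with retention of alkene geometry, fixing the E C2'=C3' alkene.

Step 6
Reactants: 11 (2R,6E)-8-(1,4-dimethoxy-3-methylnaphthalen-2-yl)-6-methyloct-6-en-2-ol
Product: 12 (2R,6E)-8-(1,4-dimethoxy-3-methylnaphthalen-2-yl)-6-methyloct-6-en-2-yl 4-methylbenzenesulfonate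
Conditions: TsCl, pyridine, DMAP (cat.), CH2Cl2, 0 °C to rt
Reagents that add atoms: 4-methylbenzenesulfonyl chloride, Cc1ccc(cc1)S(=O)(=O)Cl
Why: Sulfonylation takes place at oxygen and does not touch the C–O bond, so the R configuration at C7' is retained in the tosylate.

Step 7
Reactants: 13 (R)-citronellyl bromide ((R)-8-bromo-2,6-dimethyloct-2-ene)
Product: 15 (R)-4,8-dimethylnon-7-en-1-ol, via citronellylmagnesium bromide 14 (not isolated)
Conditions: Mg, THF, 40 °C; then CH2O (gas, from cracked (CH2O)n), 0 °C to rt; H2O work-up
Reagents that add atoms: formaldehyde, C=O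
Why: Addition of the primary Grignard reagent to formaldehyde extends the chain by the one carbon that becomes C8', while the stereocentre, three bonds from the reacting carbon, is untouched.

Step 8
Reactants: 15 (R)-4,8-dimethylnon-7-en-1-ol
Product: 16 (R)-4,8-dimethylnonan-1-ol
Conditions: H2 (1 atm), PtO2 (cat.), EtOAc, rt
Reagents that add atoms: none
Why: Heterogeneous hydrogenation saturates the isolated trisubstituted alkene; platinum is chosen because it isomerises alkenes less than palladium, so the double bond should not migrate toward the stereocentre.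

Step 9
Reactants: 16 (R)-4,8-dimethylnonan-1-ol
Product: 17 (R)-1-bromo-4,8-dimethylnonane
Conditions: CBr4, PPh3, CH2Cl2, 0 °C
Reagents that add atoms: carbon tetrabromide, BrC(Br)(Br)Br
Why: Appel reaction: the primary alcohol is activated as an alkoxyphosphonium ion and displaced by bromide in an SN2 step remote from the stereocentre.

Step 10
Reactants: 17 (R)-1-bromo-4,8-dimethylnonane; 12 (2R,6E)-8-(1,4-dimethoxy-3-methylnaphthalen-2-yl)-6-methyloct-6-en-2-yl 4-methylbenzenesulfonate
Product: 19 1,4-dimethoxy-2-methyl-3-[(2E,7R,11R)-3,7,11,15-tetramethylhexadec-2-en-1-yl]naphthalene, via (R)-4,8-dimethylnonylmagnesium bromide 18 (not isolated)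
Conditions: 17, Mg, THF, 40 °C; then 18 (1.8 equiv) added slowly to 12, CuI (10 mol %), TMEDA (20 mol %), LiOMe (1.0 equiv), THF, 0 °C; H2O work-up
Reagents that add atoms: none
Why: Grignard reagent 18 transmetalates to monovalent copper to give a TMEDA/methoxide-modified alkylcuprate, which attacks C7' of 12 from the face opposite the tosylate (SN2-type oxidative addition to a transient trivalent copper dialkyl, then reductive elimination), forging C7'–C8' and joining the C22 and C11 halves. The closest known reaction type is the copper-catalysed cross-coupling of unactivated secondary alkyl tosylates with primary alkyl Grignard reagents in the presence of TMEDA and LiOMe, which runs with inversion of configuration. No ring is closed. The new stereocentre C7' is controlled by the substrate alone: Walden inversion of the (R)-sulfonate, whose configuration was bought with 6, should give 7'R, while C11' travels unchanged in the nucleophile, three carbons from the C–Mg bond. The step needs substitution to win over E2 elimination and over bromide-for-tosylate exchange or single-electron pathways that would erode inversion, which the unhindered methylcarbinyl electrophile flanked by an unbranched CH2, the unbranched primary nucleophilic carbon and the low temperature should secure. Chemoselectivity rests on the absence of any other electrophilic site: the aryl methyl ethers, the trisubstituted C2'=C3' alkene and the doubly activated C1'H2 are inert to the cuprate at 0 °C, and C7' has no allylic or benzylic neighbour that would open ionisation or SN2' pathways.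

Step 11
Reactants: 19 1,4-dimethoxy-2-methyl-3-[(2E,7R,11R)-3,7,11,15-tetramethylhexadec-2-en-1-yl]naphthalene
Product: 20 phylloquinone (2-methyl-3-[(2E,7R,11R)-3,7,11,15-tetramethylhexadec-2-en-1-yl]naphthalene-1,4-dione)
Conditions: (NH4)2Ce(NO3)6 (2.5 equiv), MeCN/H2O, 0 °C
Reagents that add atoms: water, O
Why: Oxidative demethylation: two one-electron oxidations by tetravalent cerium convert the electron-rich 1,4-dimethoxynaphthalene, via its radical cation, attack of water and loss of methanol, into the para-quinone much faster than any oxidation of the isolated alkene, and no stereocentre is involved.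

**Compound list**

1 | menadione (2-methylnaphthalene-1,4-dione) | CC1=CC(=O)c2ccccc2C1=O | starting material
2 | menadiol (2-methylnaphthalene-1,4-diol) | Cc1cc(O)c2ccccc2c1O | intermediate
3 | 1,4-dimethoxy-2-methylnaphthalene | COc1cc(C)c(OC)c2ccccc12 | intermediate
4 | 2-(chloromethyl)-1,4-dimethoxy-3-methylnaphthalene | COc1c(C)c(CCl)c(OC)c2ccccc12 | intermediate
5 | (4-bromobut-1-yn-1-yl)trimethylsilane | C[Si](C)(C)C#CCCBr | starting material
6 | (R)-propylene oxide ((R)-2-methyloxirane) | C[C@@H]1CO1 | starting material
7 | [4-(trimethylsilyl)but-3-yn-1-yl]magnesium bromide | C[Si](C)(C)C#CCC[Mg]Br | intermediate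
8 | (R)-7-(trimethylsilyl)hept-6-yn-2-ol | C[C@@H](O)CCCC#C[Si](C)(C)C | intermediate
9 | (R)-hept-6-yn-2-ol | C[C@@H](O)CCCC#C | intermediate
10 | (E)-alkenylalane: [(1E,6R)-6-(dimethylaluminiooxy)-2-methylhept-1-en-1-yl]dimethylaluminium | C[C@@H](O[Al](C)C)CCC/C(C)=C/[Al](C)C | intermediate
11 | (2R,6E)-8-(1,4-dimethoxy-3-methylnaphthalen-2-yl)-6-methyloct-6-en-2-ol | COc1c(C)c(C/C=C(\C)CCC[C@@H](C)O)c(OC)c2ccccc12 | intermediate
12 | (2R,6E)-8-(1,4-dimethoxy-3-methylnaphthalen-2-yl)-6-methyloct-6-en-2-yl 4-methylbenzenesulfonate | COc1c(C)c(C/C=C(\C)CCC[C@@H](C)OS(=O)(=O)c3ccc(C)cc3)c(OC)c2ccccc12 | intermediate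
13 | (R)-citronellyl bromide ((R)-8-bromo-2,6-dimethyloct-2-ene) | BrCC[C@H](C)CCC=C(C)C | starting material
14 | [(R)-3,7-dimethyloct-6-en-1-yl]magnesium bromide | Br[Mg]CC[C@H](C)CCC=C(C)C | intermediate
15 | (R)-4,8-dimethylnon-7-en-1-ol | OCCC[C@H](C)CCC=C(C)C | intermediate
16 | (R)-4,8-dimethylnonan-1-ol | OCCC[C@H](C)CCCC(C)C | intermediate
17 | (R)-1-bromo-4,8-dimethylnonane | BrCCC[C@H](C)CCCC(C)C | intermediate
18 | [(R)-4,8-dimethylnonyl]magnesium bromide | Br[Mg]CCC[C@H](C)CCCC(C)C | intermediate
19 | 1,4-dimethoxy-2-methyl-3-[(2E,7R,11R)-3,7,11,15-tetramethylhexadec-2-en-1-yl]naphthalene | COc1c(C)c(C/C=C(\C)CCC[C@H](C)CCC[C@H](C)CCCC(C)C)c(OC)c2ccccc12 | intermediate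
20 | phylloquinone | CC1=C(C/C=C(\C)CCC[C@H](C)CCC[C@H](C)CCCC(C)C)C(=O)c2ccccc2C1=O | target

**Step count and risks**

Total step count: 11. Longest linear sequence: 6 steps (steps 3, 4, 5, 6, 10, 11 from 5 and 6; equally steps 1, 2, 5, 6, 10, 11 from 1).

Steps most likely to fail:

1. Step 10. The basic organometallic may eliminate the secondary sulfonate (E2) instead of substituting it, and inversion may be eroded by bromide-for-tosylate exchange or electron-transfer pathways. The fallback sets out from 17 (as its Grignard reagent 18) and comes back at 19. The same C7'–C8' bond is made on a strained electrophile: copper-catalysed SN2 opening of commercial (R)-β-butyrolactone at its methyl-bearing β-carbon (CuBr·SMe2 cat., THF/Me2S, −30 °C) should give, with inversion, (3R,7R)-3,7,11-trimethyldodecanoic acid F1. Reduction with LiAlH4 should give (3R,7R)-3,7,11-trimethyldodecan-1-ol F2, and I2/PPh3/imidazole should give (3R,7R)-1-iodo-3,7,11-trimethyldodecane F3. Alkylation of 3-lithio-1-(trimethylsilyl)propyne (from 1-(trimethylsilyl)propyne and n-BuLi, THF, −78 °C) with F3 should give trimethyl[(6R,10R)-6,10,14-trimethylpentadec-1-yn-1-yl]silane F4, and K2CO3 in MeOH should free (6R,10R)-6,10,14-trimethylpentadec-1-yne F5. Methylalumination of F5 and palladium-catalysed coupling with 4 under the conditions of step 5 rejoin the route at 19. The price is a linear instead of a convergent endgame.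

2. Step 5. Carbometalation may stall in the presence of the aluminium alkoxide, and transmetalation to palladium may be slow at the hindered, electron-rich benzylic chloride, which then homocouples or is reduced. The fallback sets out from 9 and 4 and comes back at 11, with the polarity of the coupling reversed. Methylalumination of 9 as before, quenched with I2 (THF, −30 °C), should give (2R,6E)-7-iodo-6-methylhept-6-en-2-ol F6. Zinc insertion into 4 (Zn dust, LiCl, THF, rt) should give [(1,4-dimethoxy-3-methylnaphthalen-2-yl)methyl]zinc chloride F7. Negishi coupling of F6 with an excess of F7 (Pd(OAc)2, SPhos, THF, rt) should give 11 with retention of the E geometry.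

3. Step 3. Wurtz-type homocoupling or elimination may compete while the homopropargylic Grignard reagent forms, and magnesium bromide may open the epoxide to a halohydrin. The fallback sets out from 6 and comes back at 9, by-passing 8. Opening of 6 at its CH2 terminus with but-1-ynyllithium (but-1-yne, n-BuLi, BF3·OEt2, THF, −78 °C) should give (R)-hept-4-yn-2-ol F8. The alkyne zipper reaction (KH, H2N(CH2)3NH2, 0 °C to rt) should then move the triple bond to the chain end, with the carbinol centre held as its alkoxide, to give 9.

**Further compounds**

F1 | step 10 | (3R,7R)-3,7,11-trimethyldodecanoic acid | OC(=O)C[C@H](C)CCC[C@H](C)CCCC(C)C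
F2 | step 10 | (3R,7R)-3,7,11-trimethyldodecan-1-ol | OCC[C@H](C)CCC[C@H](C)CCCC(C)C
F3 | step 10 | (3R,7R)-1-iodo-3,7,11-trimethyldodecane | ICC[C@H](C)CCC[C@H](C)CCCC(C)C
F4 | step 10 | trimethyl[(6R,10R)-6,10,14-trimethylpentadec-1-yn-1-yl]silane | C[Si](C)(C)C#CCCC[C@H](C)CCC[C@H](C)CCCC(C)C
F5 | step 10 | (6R,10R)-6,10,14-trimethylpentadec-1-yne | C#CCCC[C@H](C)CCC[C@H](C)CCCC(C)C
F6 | step 5 | (2R,6E)-7-iodo-6-methylhept-6-en-2-ol | C[C@@H](O)CCC/C(C)=C/I
F7 | step 5 | [(1,4-dimethoxy-3-methylnaphthalen-2-yl)methyl]zinc chloride | COc1c(C)c(C[Zn]Cl)c(OC)c2ccccc12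
F8 | step 3 | (R)-hept-4-yn-2-ol | C[C@@H](O)CC#CCC
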